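**Assumption:** the target is taken as the open-chain hydroperoxy enone of the SMILES, whose single stereocentre is S by CIP analysis. The side chain is numbered C1 (ArOCH2) to C8, so the target is C1(OAr)–C2(OOH)–C3(=CH2)–C4H2–C5(=O)–C6H=C7(CH3)–C8.

## Retrosynthetic overview

1. C2–OOH: SN2 displacement with inversion of a (2R)-allylic mesylate by a ketal-masked hydroperoxide; the C5 enone comes from late oxidation of a C5 carbinol, after the basic peroxide step.
2. C4–C5: Hosomi–Sakurai addition of a 2-(silylmethyl)allyl unit to 3-methylbut-2-enal.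
3. C2 stereocentre: ketoreductase reduction of an achiral α-aryloxy α'-methylene ketone; this is the first and only permanent stereocentre.
4. C2–C3: Weinreb amide plus vinyl Grignard reagent; C1–OAr: Williamson alkylation of methyl vanillate.
5. Rings: none is formed; the benzene ring is bought in methyl vanillate.

## Route

Step 1
Reactants: 1 methyl vanillate (methyl 4-hydroxy-3-methoxybenzoate); 2 2-chloro-N-methoxy-N-methylacetamide
Product: 4 methyl 3-methoxy-4-{2-[methoxy(methyl)amino]-2-oxoethoxy}benzoate, via potassium phenolate 3 (not isolated)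
Conditions: K2CO3, KI (cat.), DMF, 60 °C
Reagents that add atoms: none
Why: Williamson ether synthesis, in which the phenolate displaces the activated α-chloro amide chloride by SN2 (iodide-assisted) and no stereocentre is involved.

Step 2
Reactants: 4 methyl 3-methoxy-4-{2-[methoxy(methyl)amino]-2-oxoethoxy}benzoate; 5 2-bromo-3-(trimethylsilyl)prop-1-ene
Product: 8 methyl 3-methoxy-4-({2-oxo-3-[(trimethylsilyl)methyl]but-3-en-1-yl}oxy)benzoate, via vinyl Grignard reagent 6 (not isolated), via bromomagnesium hemiaminal chelate 7 (not isolated)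
Conditions: 5, Mg, THF, rt; then added to 4 (1.15 equiv of 6), THF, −40 → 0 °C; cold 0.5 M HCl quench
Reagents that add atoms: none
Why: Weinreb ketone synthesis, in which the vinyl Grignard reagent adds once to the chelating N-methoxy-N-methylamide (far more electrophilic at −40 °C than the para-alkoxy-deactivated methyl benzoate) and the chelate releases the ketone only on quench.

Step 3
Reactants: 8 methyl 3-methoxy-4-({2-oxo-3-[(trimethylsilyl)methyl]but-3-en-1-yl}oxy)benzoate
Product: 9 methyl 4-({(2R)-2-hydroxy-3-[(trimethylsilyl)methyl]but-3-en-1-yl}oxy)-3-methoxybenzoate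
Conditions: ketoreductase (R-selective, NADPH-dependent alcohol dehydrogenase, oxidoreductase class EC 1.1.1, chosen from a screening panel), NADP+ (cat.), iPrOH (15 vol%), DMSO (5 vol%), KH2PO4/K2HPO4 buffer pH 7.0, 30 °C
Reagents that add atoms: none
Why: Enzymatic asymmetric ketone reduction, in which the ketoreductase delivers hydride from NADPH (recycled by isopropanol) to one enantiotopic face of the prochiral ketone and so sets C2 as R, leaving the C=C bond, the ester and the allylsilane untouched at pH 7.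

Step 4
Reactants: 9 methyl 4-({(2R)-2-hydroxy-3-[(trimethylsilyl)methyl]but-3-en-1-yl}oxy)-3-methoxybenzoate
Product: 10 methyl 4-({(2R)-2-acetoxy-3-[(trimethylsilyl)methyl]but-3-en-1-yl}oxy)-3-methoxybenzoate
Conditions: Ac2O, pyridine, DMAP (cat.), CH2Cl2, 0 °C → rt
Reagents that add atoms: acetic anhydride CC(=O)OC(C)=O
Why: DMAP-catalysed O-acylation at oxygen (C2 retained) gives a 2-(silylmethyl)allyl acetate, a motif that tolerates Lewis-acid allylsilane chemistry and keeps the C2 oxygen distinguishable from the C5 oxygen made next.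

Step 5
Reactants: 10 methyl 4-({(2R)-2-acetoxy-3-[(trimethylsilyl)methyl]but-3-en-1-yl}oxy)-3-methoxybenzoate; 11 3-methylbut-2-enal
Product: 13 methyl 4-{[(2R)-2-acetoxy-5-hydroxy-7-methyl-3-methylideneoct-6-en-1-yl]oxy}-3-methoxybenzoate (about 1:1 C5 epimers), via difluoroboryl ether 12 (not isolated)
Conditions: BF3·OEt2 (1.1 equiv), CH2Cl2, −78 °C; then H2O/NaHCO3 work-up
Reagents that add atoms: none
Why: Hosomi–Sakurai allylation, in which the BF3-activated enal is attacked 1,2 by the terminal CH2 of the allylsilane (SE2') and loss of silicon regenerates the 1,1-disubstituted alkene; C2 is untouched and the unselective C5 centre is erased by oxidation in step 12.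

Step 6
Reactants: 13 methyl 4-{[(2R)-2-acetoxy-5-hydroxy-7-methyl-3-methylideneoct-6-en-1-yl]oxy}-3-methoxybenzoate
Product: 14 methyl 4-{[(2R)-2-acetoxy-5-(tert-butyldimethylsilyloxy)-7-methyl-3-methylideneoct-6-en-1-yl]oxy}-3-methoxybenzoate
Conditions: TBSCl, imidazole, DMF, rt
Reagents that add atoms: tert-butyldimethylsilyl chloride CC(C)(C)[Si](C)(C)Cl
Why: Imidazole-promoted silylation protects the C5 carbinol as a base-stable ether, so that it cannot close onto C2 (five-membered ether formation) during the later displacement.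

Step 7
Reactants: 14 methyl 4-{[(2R)-2-acetoxy-5-(tert-butyldimethylsilyloxy)-7-methyl-3-methylideneoct-6-en-1-yl]oxy}-3-methoxybenzoate
Product: 15 methyl 4-{[(2R)-5-(tert-butyldimethylsilyloxy)-2-hydroxy-7-methyl-3-methylideneoct-6-en-1-yl]oxy}-3-methoxybenzoate
Conditions: K2CO3 (0.3 equiv), MeOH, 0 °C
Reagents that add atoms: none
Why: Base-catalysed transesterification (methanolysis) removes only the acetate, because exchange at the aryl methyl ester is degenerate in methanol and the silyl ether is stable; C2 is retained.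

Step 8
Reactants: 15 methyl 4-{[(2R)-5-(tert-butyldimethylsilyloxy)-2-hydroxy-7-methyl-3-methylideneoct-6-en-1-yl]oxy}-3-methoxybenzoate
Product: 16 methyl 4-{[(2R)-5-(tert-butyldimethylsilyloxy)-2-(methanesulfonyloxy)-7-methyl-3-methylideneoct-6-en-1-yl]oxy}-3-methoxybenzoate (used crude)
Conditions: Ms2O, Et3N, CH2Cl2, −20 °C
Reagents that add atoms: methanesulfonic anhydride CS(=O)(=O)OS(C)(=O)=O
Why: O-sulfonylation leaves the C2–O bond intact (retention), and the anhydride avoids chloride ion that could displace the allylic sulfonate.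

Step 9
Reactants: 17 2,3-dimethylbut-2-ene
Product: 20 2-hydroperoxy-2-methoxypropane (2-methoxyprop-2-yl hydroperoxide; kept cold in solution), via primary ozonide 18 (not isolated), via acetone O-oxide 19 (not isolated)
Conditions: O3, MeOH/CH2Cl2, −78 °C; concentrate cold behind a shield
Reagents that add atoms: ozone [O-][O+]=O; methanol CO
Why: Ozonolysis in methanol, in which Criegee cycloreversion of the primary ozonide gives acetone and the carbonyl oxide, and methanol traps the carbonyl oxide as the α-methoxy hydroperoxide.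

Step 10
Reactants: 16 methyl 4-{[(2R)-5-(tert-butyldimethylsilyloxy)-2-(methanesulfonyloxy)-7-methyl-3-methylideneoct-6-en-1-yl]oxy}-3-methoxybenzoate; 20 2-hydroperoxy-2-methoxypropane
Product: 22 methyl 4-{[(2S)-5-(tert-butyldimethylsilyloxy)-2-[(2-methoxypropan-2-yl)peroxy]-7-methyl-3-methylideneoct-6-en-1-yl]oxy}-3-methoxybenzoate, via cesium peroxide salt 21 (not isolated)
Conditions: 20 (2 equiv), CsOH·H2O (1.5 equiv), DMF, 0 °C; then 16, 0 °C
Reagents that add atoms: none
Why: SN2 alkylation of the α-effect peroxide anion at the secondary allylic mesylate inverts C2 from R to S, and the β-aryloxy group disfavours ionisation so the displacement stays stereospecific.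

Step 11
Reactants: 22 methyl 4-{[(2S)-5-(tert-butyldimethylsilyloxy)-2-[(2-methoxypropan-2-yl)peroxy]-7-methyl-3-methylideneoct-6-en-1-yl]oxy}-3-methoxybenzoate
Product: 23 methyl 4-{[(2S)-5-hydroxy-2-[(2-methoxypropan-2-yl)peroxy]-7-methyl-3-methylideneoct-6-en-1-yl]oxy}-3-methoxybenzoate
Conditions: Bu4NF/AcOH (1:1), THF, rt
Reagents that add atoms: none
Why: Fluoride-mediated desilylation buffered with acetic acid is neither basic enough for Kornblum–DeLaMare fragmentation of the secondary peroxide nor acidic enough to cleave the peroxy ketal.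

Step 12
Reactants: 23 methyl 4-{[(2S)-5-hydroxy-2-[(2-methoxypropan-2-yl)peroxy]-7-methyl-3-methylideneoct-6-en-1-yl]oxy}-3-methoxybenzoate
Product: 24 methyl 3-methoxy-4-{[(2S)-2-[(2-methoxypropan-2-yl)peroxy]-7-methyl-3-methylidene-5-oxooct-6-en-1-yl]oxy}benzoate
Conditions: Dess–Martin periodinane, pyridine, CH2Cl2, 0 °C → rt
Reagents that add atoms: none
Why: Dess–Martin oxidation converts both C5 epimers of the allylic alcohol into the single enone under buffered, non-basic conditions that keep the 3-methylidene group out of conjugation and leave the peroxy ketal intact.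

Step 13
Reactants: 24 methyl 3-methoxy-4-{[(2S)-2-[(2-methoxypropan-2-yl)peroxy]-7-methyl-3-methylidene-5-oxooct-6-en-1-yl]oxy}benzoate
Product: 25 methyl 4-{[(2S)-2-hydroperoxy-7-methyl-3-methylidene-5-oxooct-6-en-1-yl]oxy}-3-methoxybenzoate (CNP0338697.1)
Conditions: AcOH/THF/H2O (4:2:1), rt
Reagents that add atoms: none
Why: Mild acid-catalysed hydrolysis of the peroxy ketal (through a peroxycarbenium ion, giving acetone and methanol) releases the hydroperoxide without touching the C2–O bond, the skipped enone or the ester.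

## Compound list

1 | methyl vanillate (methyl 4-hydroxy-3-methoxybenzoate) | COC(=O)c1ccc(O)c(OC)c1 | starting material
2 | 2-chloro-N-methoxy-N-methylacetamide | CON(C)C(=O)CCl | starting material
3 | potassium 2-methoxy-4-(methoxycarbonyl)phenolate (not isolated) | COC(=O)c1ccc([O-])c(OC)c1.[K+] | intermediate
4 | methyl 3-methoxy-4-{2-[methoxy(methyl)amino]-2-oxoethoxy}benzoate | COC(=O)c1ccc(OCC(=O)N(C)OC)c(OC)c1 | intermediate
5 | 2-bromo-3-(trimethylsilyl)prop-1-ene | C=C(Br)C[Si](C)(C)C | starting material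
6 | bromo[3-(trimethylsilyl)prop-1-en-2-yl]magnesium (not isolated) | C=C([Mg]Br)C[Si](C)(C)C | intermediate
7 | bromomagnesium alkoxide of the tetrahedral N-methoxy-N-methyl hemiaminal adduct of 4 and 6 (not isolated; transient centre, lost on collapse) | COC(=O)c1ccc(OCC(O[Mg]Br)(N(C)OC)C(=C)C[Si](C)(C)C)c(OC)c1 | intermediate
8 | methyl 3-methoxy-4-({2-oxo-3-[(trimethylsilyl)methyl]but-3-en-1-yl}oxy)benzoate | COC(=O)c1ccc(OCC(=O)C(=C)C[Si](C)(C)C)c(OC)c1 | intermediate
9 | methyl 4-({(2R)-2-hydroxy-3-[(trimethylsilyl)methyl]but-3-en-1-yl}oxy)-3-methoxybenzoate | C=C(C[Si](C)(C)C)[C@H](COc1ccc(C(=O)OC)cc1OC)O | intermediate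
10 | methyl 4-({(2R)-2-acetoxy-3-[(trimethylsilyl)methyl]but-3-en-1-yl}oxy)-3-methoxybenzoate | C=C(C[Si](C)(C)C)[C@H](COc1ccc(C(=O)OC)cc1OC)OC(C)=O | intermediate
11 | 3-methylbut-2-enal | CC(C)=CC=O | starting material
12 | C5 O-difluoroboryl ether of 13 (not isolated; C5 epimers) | C=C(CC(OB(F)F)C=C(C)C)[C@H](COc1ccc(C(=O)OC)cc1OC)OC(C)=O | intermediate
13 | methyl 4-{[(2R)-2-acetoxy-5-hydroxy-7-methyl-3-methylideneoct-6-en-1-yl]oxy}-3-methoxybenzoate (C5 epimers) | C=C(CC(O)C=C(C)C)[C@H](COc1ccc(C(=O)OC)cc1OC)OC(C)=O | intermediate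
14 | methyl 4-{[(2R)-2-acetoxy-5-(tert-butyldimethylsilyloxy)-7-methyl-3-methylideneoct-6-en-1-yl]oxy}-3-methoxybenzoate (C5 epimers) | C=C(CC(O[Si](C)(C)C(C)(C)C)C=C(C)C)[C@H](COc1ccc(C(=O)OC)cc1OC)OC(C)=O | intermediate
15 | methyl 4-{[(2R)-5-(tert-butyldimethylsilyloxy)-2-hydroxy-7-methyl-3-methylideneoct-6-en-1-yl]oxy}-3-methoxybenzoate (C5 epimers) | C=C(CC(O[Si](C)(C)C(C)(C)C)C=C(C)C)[C@H](COc1ccc(C(=O)OC)cc1OC)O | intermediate
16 | methyl 4-{[(2R)-5-(tert-butyldimethylsilyloxy)-2-(methanesulfonyloxy)-7-methyl-3-methylideneoct-6-en-1-yl]oxy}-3-methoxybenzoate (C5 epimers) | C=C(CC(O[Si](C)(C)C(C)(C)C)C=C(C)C)[C@H](COc1ccc(C(=O)OC)cc1OC)OS(C)(=O)=O | intermediate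
17 | 2,3-dimethylbut-2-ene | CC(C)=C(C)C | starting material
18 | 4,4,5,5-tetramethyl-1,2,3-trioxolane (primary ozonide, not isolated) | CC1(C)OOOC1(C)C | intermediate
19 | propan-2-one O-oxide (acetone O-oxide, not isolated) | CC(C)=[O+][O-] | intermediate
20 | 2-hydroperoxy-2-methoxypropane | COC(C)(C)OO | intermediate
21 | cesium 2-methoxypropan-2-yl peroxide (not isolated) | COC(C)(C)O[O-].[Cs+] | intermediate
22 | methyl 4-{[(2S)-5-(tert-butyldimethylsilyloxy)-2-[(2-methoxypropan-2-yl)peroxy]-7-methyl-3-methylideneoct-6-en-1-yl]oxy}-3-methoxybenzoate (C5 epimers) | C=C(CC(O[Si](C)(C)C(C)(C)C)C=C(C)C)[C@@H](COc1ccc(C(=O)OC)cc1OC)OOC(C)(C)OC | intermediate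
23 | methyl 4-{[(2S)-5-hydroxy-2-[(2-methoxypropan-2-yl)peroxy]-7-methyl-3-methylideneoct-6-en-1-yl]oxy}-3-methoxybenzoate (C5 epimers) | C=C(CC(O)C=C(C)C)[C@@H](COc1ccc(C(=O)OC)cc1OC)OOC(C)(C)OC | intermediate
24 | methyl 3-methoxy-4-{[(2S)-2-[(2-methoxypropan-2-yl)peroxy]-7-methyl-3-methylidene-5-oxooct-6-en-1-yl]oxy}benzoate | C=C(CC(=O)C=C(C)C)[C@@H](COc1ccc(C(=O)OC)cc1OC)OOC(C)(C)OC | intermediate
25 | methyl 4-{[(2S)-2-hydroperoxy-7-methyl-3-methylidene-5-oxooct-6-en-1-yl]oxy}-3-methoxybenzoate | C=C(CC(=O)C=C(C)C)[C@@H](COc1ccc(C(=O)OC)cc1OC)OO | target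

## Step count and risks

Total step count: 13.
Longest linear sequence: 12 steps (1 → 25 through steps 1–8 and 10–13); step 9 is a one-step side branch that makes reagent 20.

Three steps most likely to fail:

**Step 10 (peroxide SN2 at the allylic mesylate).** The bulky tertiary peroxide anion may give allylic transposition (SN2') or elimination instead of direct substitution. The fallback sets out from mesylate 16, which is displaced with the small hydroperoxide anion (50% aqueous H2O2, CsOH·H2O, DMF/THF, 0 °C, inversion) to give the free hydroperoxide methyl 4-{[(2S)-5-(tert-butyldimethylsilyloxy)-2-hydroperoxy-7-methyl-3-methylideneoct-6-en-1-yl]oxy}-3-methoxybenzoate F6. The ketal is then built on oxygen by acid-catalysed addition of the OOH group to 2-methoxypropene (PPTS cat., CH2Cl2, 0 °C), and the route is rejoined at 22.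

**Step 5 (Sakurai addition to the enal).** BF3 may ionise the prenyl-type carbinol being formed or react sluggishly with the β,β-disubstituted enal. The fallback sets out from allylsilane 10, which is acylated with 3-methylbut-2-enoyl chloride (TiCl4, CH2Cl2, −78 °C, Friedel–Crafts-type acylation of the allylsilane with loss of silicon) to give the β,γ-unsaturated ketone methyl 4-{[(2R)-2-acetoxy-7-methyl-3-methylidene-5-oxooct-6-en-1-yl]oxy}-3-methoxybenzoate F5. Luche 1,2-reduction (NaBH4, CeCl3·7H2O, MeOH, −40 °C) then gives the C5 carbinol, and the route is rejoined at 13.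

**Step 2 (Grignard addition in the presence of the aryl ester).** The methyl benzoate may compete for the organometallic; the same detour also helps if 8 proves a poor enzyme substrate. The fallback sets out from 2 and 5, with Grignard reagent 6 made as before.
- Reagent 6 is added to chloro amide 2 (THF, −40 °C), with no ester present, through the bromomagnesium hemiaminal chelate F1, and gives 1-chloro-3-[(trimethylsilyl)methyl]but-3-en-2-one F2 on acidic quench.
- An R-selective ketoreductase (NADP+, iPrOH, buffer pH 7) reduces this to (2R)-1-chloro-3-[(trimethylsilyl)methyl]but-3-en-2-ol F3.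
- K2CO3 in DMF at 60 °C with methyl vanillate 1 closes the chlorohydrin to (2R)-2-[3-(trimethylsilyl)prop-1-en-2-yl]oxirane F4, which the phenolate opens at the terminal CH2 in the same pot.
- C2 is untouched throughout, and the route is rejoined at 9.

## Further compounds

F1 | step 2 | bromomagnesium alkoxide of the tetrahedral N-methoxy-N-methyl hemiaminal adduct of 2 and 6 | CON(C)C(CCl)(O[Mg]Br)C(=C)C[Si](C)(C)C
F2 | step 2 | 1-chloro-3-[(trimethylsilyl)methyl]but-3-en-2-one | C=C(C[Si](C)(C)C)C(=O)CCl
F3 | step 2 | (2R)-1-chloro-3-[(trimethylsilyl)methyl]but-3-en-2-ol | C=C(C[Si](C)(C)C)[C@H](CCl)O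
F4 | step 2 | (2R)-2-[3-(trimethylsilyl)prop-1-en-2-yl]oxirane | C=C(C[Si](C)(C)C)[C@@H]1CO1
F5 | step 5 | methyl 4-{[(2R)-2-acetoxy-7-methyl-3-methylidene-5-oxooct-6-en-1-yl]oxy}-3-methoxybenzoate | C=C(CC(=O)C=C(C)C)[C@H](COc1ccc(C(=O)OC)cc1OC)OC(C)=O
F6 | step 10 | methyl 4-{[(2S)-5-(tert-butyldimethylsilyloxy)-2-hydroperoxy-7-methyl-3-methylideneoct-6-en-1-yl]oxy}-3-methoxybenzoate | C=C(CC(O[Si](C)(C)C(C)(C)C)C=C(C)C)[C@@H](COc1ccc(C(=O)OC)cc1OC)OO
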